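## Structural features

The target is a benzene ring (ring A; thymol numbering C1–C6, C7 benzylic, C8–C10 side chain) with a 1,2,4-pattern. C3 carries a phenolic (E)-2-methylbut-2-enoate (tiglate). C4, ortho to it, carries the quaternary carbon C8 of a 2,2-disubstituted oxirane (C8, C9, O8), and C8 also bears C10H2–O–isobutyryl. C1, para to C4, carries C7H2–O–isobutyryl.

C8 is the only stereocentre, (R), and has no stereochemical neighbour, so its configuration must come from a reagent or catalyst.

Three groups are fragile. The C8–O bond (tertiary, benzylic, ortho to O3) ionises with acid and is opened by a free ortho phenol. The aryl tiglate is an active ester that transfers to any nearby alkoxide. The benzylic isobutyrate rules out hydrogenolysis.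

Ring A is not the problem: its O3/C4/C1 pattern is that of commercial 4-bromo-3-hydroxybenzyl compounds, so aryne or ring-synthesis plans would add work.

The real difficulty is C8: a fully substituted carbon bearing aryl, oxygen and two CH2–O arms (C9 and C10) that differ only in what their oxygens are bound to. C8 is the central carbon of a 2-arylglycerol.

This is the feature used. If C9 is bonded to O10 instead of O8, the atoms C9, C8, C10 and O10 form an oxetane with a mirror plane through C8, and the stereocentre vanishes. The key step runs this in the forward sense by opening one of the two enantiotopic CH2–O bonds of that oxetane.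

A useful corollary: at the 2-arylglycidol stage a Payne rearrangement is degenerate and returns the same enantiomer (inversion at C8 is offset by exchange of the roles of C9 and C10). An acyl shift between the two arm oxygens of an open-chain monoester would instead give the enantiomer.

## Logic of the disconnections

**14 ⇒ 12.** The phenolic O3–C(=O) bond of the tiglate is cut. It is the most electrophilic ester and sits ortho to C8, so an alkoxide on O8 (needed to close the oxirane) would take the acyl group through a six-membered transfer. The tiglate must therefore come last. What remains has only one kind of ester. The forward step must unmask O3 without acid and acylate it before the ortho phenoxide (13) can attack the oxirane.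

**12 ⇒ 11.** The two O–isobutyryl bonds (O7 and O10) are cut together, since both carry the same acyl group. This leaves an epoxy diol whose phenol is still masked as an allyl ether. The forward acylation must be basic and buffered so the oxirane survives.

**11 ⇒ 9.** The oxirane bond O8–C9 is cut; C9 becomes CH2Br and all oxygens are silylated. The acid-labile three-membered ring is exchanged for a stable open-chain compound. The forward closure (through 10) needs the tertiary alkoxide to attack C9 (3-exo-tet) faster than the primary alkoxide re-forms an oxetane (4-exo-tet). No bond to C8 is involved.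

**9 ⇒ 7 (key disconnection).** C9 is joined to O10 with formal loss of TMSBr: the retron of a 1,3-bromohydrin is an oxetane. The stereocentre disappears, because 7 is achiral. In one sentence, the route rests on catalyst-controlled delivery of bromide to one of the two enantiotopic ring CH2 groups of 7. The forward step must make that choice and put bromine on the carbon that is to become C9.

**7 ⇒ 3 + 4.** The C4–C8 bond is cut. The whole C9–C8–C10–O unit, with both arms already tied together, comes from the commercial ketone 4. The aryl nucleophile (5) is fixed at C4 by the bromine of 3, and the alkoxide (6) is capped in the same flask.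

**3 ⇒ 2 ⇒ 1.** The O7–Si and O3–allyl bonds are cut. The phenol and the benzylic alcohol of 1 are told apart by acidity. The allyl ether must survive the organolithium, TMSBr and fluoride, and must leave later under zerovalent palladium in the presence of the oxirane and the esters. The silyl ether must fall together with the TMS groups.

## Other disconnections considered

**Alternative 1:** The first plan to come to mind cuts both C–O bonds of the oxirane and goes back to the 1,1-disubstituted allylic alcohol A1. The forward key step is a Sharpless asymmetric epoxidation (Ti(OiPr)4, tartrate ester, t-BuOOH), leading after desilylation to 11. It is a sound route and is kept as the fallback for the key step. The chosen plan is preferred for three reasons. The product of epoxidising A1 is a tertiary benzylic epoxide ortho to an oxygen donor, generated in the presence of a Lewis-acidic tetravalent titanium alkoxide and free alcohols, which invites opening at C8. A1 needs a separate C–C bond construction, whereas 4 delivers the three-carbon unit in one addition. And it is the route the test sentence is meant to exclude.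

**Alternative 2:** The O10–acyl bond is "cut" in the sense of a group-selective acylation. The open-chain prochiral triol A2 would be mono-isobutyrylated (lipase, or CuCl2 with a bisoxazoline ligand) to monoester A3, followed by sulfonylation of the remaining primary hydroxyl and closure. This uses the same symmetry as the chosen plan but is weaker on two counts. In A3 the ester and the free primary hydroxyl are the two former enantiotopic arms, so a degenerate 1,3-acyl shift through a six-membered ortho ester intermediate converts A3 into its enantiomer, and every later basic step (sulfonylation, closure) threatens the enantiomeric purity. In 9 the arms are C–Br and C–OSi and cannot exchange. In addition, A2 needs a protected dihydroxyacetone and a deprotection, which is at least one step more than the oxetane.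

**Alternative 3:** The C8–C9 and C9–O8 bonds are cut together. A catalytic asymmetric Corey–Chaykovsky methylene transfer (dimethyloxosulfonium methylide with the complex LaLi3(binaphthoxide)3) to the α-acyloxy ketone A4 would give 12 directly. This is the shortest on paper. However, that catalyst class distinguishes a methyl group from a larger group; here the carbonyl is flanked by an ortho-substituted aryl group and a CH2OCOR group, for which no facial preference can be argued. The basic ylide also threatens A4 by enolisation and acyl transfer. The oxetane opening discriminates at a primary carbon remote from such functionality.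

Key step: step 4

Assumption: compounds 1 and 4 are taken as commercial; 1 is otherwise one borane reduction away from commercial 4-bromo-3-hydroxybenzoic acid.

Assumption: which enantiomer of the squaramide catalyst gives (S)-9 from this ortho-alkoxyaryl oxetane cannot be fixed on paper. The enantiomer that does so is meant; both are equally accessible from (S)- or (R)-tert-leucine.

## Steps

Step 1
Reactants: 1 2-bromo-5-(hydroxymethyl)phenol
Product: 2 [4-bromo-3-(prop-2-en-1-yloxy)phenyl]methanol
Conditions: allyl bromide (1.1 equiv), K2CO3, acetone, 56 °C
Reagents that add atoms: allyl bromide, C=CCBr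
Why: Williamson O-alkylation; K2CO3 deprotonates only the phenol, which is several pKa units more acidic than the benzylic alcohol, so the allyl group goes to O3 alone.

Step 2
Reactants: 2 [4-bromo-3-(prop-2-en-1-yloxy)phenyl]methanol
Product: 3 tert-butyl{[4-bromo-3-(prop-2-en-1-yloxy)phenyl]methoxy}dimethylsilane
Conditions: TBSCl, imidazole, DMF, 23 °C
Reagents that add atoms: tert-butyldimethylsilyl chloride, CC(C)(C)[Si](C)(C)Cl
Why: Standard imidazole-mediated silylation of a primary alcohol; the TBS ether should survive n-BuLi and TMSBr at −78 °C and is removed together with the TMS groups in step 5.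

Step 3
Reactants: 3 tert-butyl{[4-bromo-3-(prop-2-en-1-yloxy)phenyl]methoxy}dimethylsilane; 4 oxetan-3-one
Product: 7 3-[4-(TBS-oxymethyl)-2-(prop-2-en-1-yloxy)phenyl]-3-(trimethylsilyloxy)oxetane, via aryllithium 5 (not isolated), via lithium oxetan-3-olate 6 (not isolated)
Conditions: n-BuLi, THF, −78 °C; then 4, −78 °C; then TMSCl, −78 to 23 °C
Reagents that add atoms: chlorotrimethylsilane, C[Si](C)(C)Cl
Why: Bromine–lithium exchange at −78 °C is faster than deprotonation or carbolithiation of the allyl ether and fixes the nucleophilic carbon at C4; 1,2-addition of 5 to the strained, unhindered ketone 4 gives alkoxide 6, which TMSCl silylates in the same flask. The product is achiral (mirror plane through C8, the aryl group and the silyloxy oxygen).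

Step 4
Reactants: 7 3-[4-(TBS-oxymethyl)-2-(prop-2-en-1-yloxy)phenyl]-3-(trimethylsilyloxy)oxetane
Product: 9 (2S)-3-bromo-2-[4-(TBS-oxymethyl)-2-(prop-2-en-1-yloxy)phenyl]-1,2-bis(trimethylsilyloxy)propane, via silyloxetanium bromide 8 (not isolated)
Conditions: TMSBr (1.3 equiv), chiral squaramide hydrogen-bond-donor catalyst (tert-leucine 2-arylpyrrolidine amide type, 5 mol%), t-BuOMe, −78 °C; Et3N quench
Reagents that add atoms: bromotrimethylsilane, C[Si](C)(C)Br
Why: The oxetane oxygen of 7, the most basic and least hindered oxygen, is silylated by TMSBr while the bromide is held by the two N–H bonds of the squaramide, giving ion pair 8; the catalyst-bound bromide then opens one of the two enantiotopic CH2–O bonds by SN2 attack at a primary carbon, which is the enantiodetermining event. The closest known reaction type is the chiral squaramide-catalysed enantioselective addition of TMSBr to 3-substituted and 3,3-disubstituted oxetanes to give 1,3-bromohydrin silyl ethers. No ring is closed here: the four-membered ring is opened, and the oxirane is closed only in step 5 in the 3-exo-tet mode. The one new stereocentre, C8, is controlled by the catalyst alone (enantiotopic group selection), and since no bond to C8 is made or broken it cannot be lost by ionisation during the substitution. The step needs enantiotopic discrimination, which rests on the large steric and electronic difference between the two C8 substituents (a π-rich ortho-alkoxyaryl group that can stack against the aryl group of the catalyst, and a compact OSiMe3 group), and chemoselectivity for the oxetane oxygen over the allyl ether and silyl ether oxygens, which its strain-enhanced basicity and the low temperature should secure. The tertiary hydroxyl is capped as its TMS ether so that no HBr, the source of a racemic background opening, is released. The two arms of 9 are C–Br and C–OSi, which cannot exchange roles: the brominated carbon becomes C9 of the oxirane and the carbon that keeps the ring oxygen becomes C10.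

Step 5
Reactants: 9 (2S)-3-bromo-2-[4-(TBS-oxymethyl)-2-(prop-2-en-1-yloxy)phenyl]-1,2-bis(trimethylsilyloxy)propane
Product: 11 {(2S)-2-[4-(hydroxymethyl)-2-(prop-2-en-1-yloxy)phenyl]oxiran-2-yl}methanol, via bromo triol 10 (not isolated)
Conditions: TBAF (3.5 equiv), THF, 0 to 23 °C
Reagents that add atoms: none
Why: Fluoride removes all three silyl groups and the tertiary alkoxide of 10 displaces bromide at C9 in an intramolecular Williamson reaction (3-exo-tet), which should be far faster than 4-exo-tet return of the primary alkoxide to an oxetane. No bond to C8 is touched, so the configuration set in step 4 is kept (the descriptor stays S), and a Payne rearrangement of 11 under these conditions would be degenerate and return the same enantiomer.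

Step 6
Reactants: 11 {(2S)-2-[4-(hydroxymethyl)-2-(prop-2-en-1-yloxy)phenyl]oxiran-2-yl}methanol
Product: 12 {(2R)-2-[4-{[(2-methylpropanoyl)oxy]methyl}-2-(prop-2-en-1-yloxy)phenyl]oxiran-2-yl}methyl 2-methylpropanoate
Conditions: (i-PrCO)2O (3 equiv), Et3N, DMAP (cat.), CH2Cl2, 0 to 23 °C
Reagents that add atoms: isobutyric anhydride, CC(C)C(=O)OC(=O)C(C)C
Why: DMAP-catalysed acylation of both primary alcohols (O7 and O10) with one reagent; the buffered basic medium should leave the oxirane and the allyl ether untouched. The descriptor changes from S to R only because the CIP rank of C10 rises above that of C9 on acylation; no bond at C8 changes.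

Step 7
Reactants: 12 {(2R)-2-[4-{[(2-methylpropanoyl)oxy]methyl}-2-(prop-2-en-1-yloxy)phenyl]oxiran-2-yl}methyl 2-methylpropanoate
Product: 14 5-{[(2-methylpropanoyl)oxy]methyl}-2-[(2R)-2-{[(2-methylpropanoyl)oxy]methyl}oxiran-2-yl]phenyl (2E)-2-methylbut-2-enoate, via sodium phenoxide 13 (not isolated)
Conditions: Pd(PPh3)4 (5 mol%), TolSO2Na (1.1 equiv), THF/DMF, 0 to 23 °C; then tigloyl chloride (1.5 equiv), −20 °C
Reagents that add atoms: (E)-2-methylbut-2-enoyl chloride (tigloyl chloride), C/C=C(\C)C(Cl)=O
Why: Zerovalent palladium ionises the aryl allyl ether (Tsuji–Trost type π-allyl formation) and the sulfinate captures the allyl group irreversibly as a sulfone, leaving sodium phenoxide 13; this is acylated at once by tigloyl chloride without an amine base, so neither deconjugation through a vinylketene nor loss of the (E) geometry is expected. The phenol is never present in neutral form next to the oxirane, and attack of the phenoxide on C9 would be a disfavoured 5-endo opening.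

## Compound list

1 | 2-bromo-5-(hydroxymethyl)phenol | OCc1ccc(Br)c(O)c1 | starting material
2 | [4-bromo-3-(prop-2-en-1-yloxy)phenyl]methanol | C=CCOc1cc(CO)ccc1Br | intermediate
3 | tert-butyl{[4-bromo-3-(prop-2-en-1-yloxy)phenyl]methoxy}dimethylsilane | C=CCOc1cc(CO[Si](C)(C)C(C)(C)C)ccc1Br | intermediate
4 | oxetan-3-one | O=C1COC1 | starting material
5 | [4-(TBS-oxymethyl)-2-(prop-2-en-1-yloxy)phenyl]lithium (aryllithium) | C=CCOc1cc(CO[Si](C)(C)C(C)(C)C)ccc1[Li] | intermediate
6 | lithium 3-[4-(TBS-oxymethyl)-2-(prop-2-en-1-yloxy)phenyl]oxetan-3-olate | C=CCOc1cc(CO[Si](C)(C)C(C)(C)C)ccc1C1(O[Li])COC1 | intermediate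
7 | 3-[4-(TBS-oxymethyl)-2-(prop-2-en-1-yloxy)phenyl]-3-(trimethylsilyloxy)oxetane (achiral) | C=CCOc1cc(CO[Si](C)(C)C(C)(C)C)ccc1C1(O[Si](C)(C)C)COC1 | intermediate
8 | 1-(trimethylsilyl)oxetan-1-ium bromide of 7 (ion pair bound to the catalyst) | C=CCOc1cc(CO[Si](C)(C)C(C)(C)C)ccc1C1(O[Si](C)(C)C)C[O+]([Si](C)(C)C)C1.[Br-] | intermediate
9 | (2S)-3-bromo-2-[4-(TBS-oxymethyl)-2-(prop-2-en-1-yloxy)phenyl]-1,2-bis(trimethylsilyloxy)propane | C=CCOc1cc(CO[Si](C)(C)C(C)(C)C)ccc1[C@@](O[Si](C)(C)C)(CBr)CO[Si](C)(C)C | intermediate
10 | (2S)-3-bromo-2-[4-(hydroxymethyl)-2-(prop-2-en-1-yloxy)phenyl]propane-1,2-diol | C=CCOc1cc(CO)ccc1[C@@](O)(CBr)CO | intermediate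
11 | {(2S)-2-[4-(hydroxymethyl)-2-(prop-2-en-1-yloxy)phenyl]oxiran-2-yl}methanol | C=CCOc1cc(CO)ccc1[C@]1(CO)CO1 | intermediate
12 | {(2R)-2-[4-{[(2-methylpropanoyl)oxy]methyl}-2-(prop-2-en-1-yloxy)phenyl]oxiran-2-yl}methyl 2-methylpropanoate | C=CCOc1cc(COC(=O)C(C)C)ccc1[C@]1(COC(=O)C(C)C)CO1 | intermediate
13 | sodium 5-{[(2-methylpropanoyl)oxy]methyl}-2-[(2R)-2-{[(2-methylpropanoyl)oxy]methyl}oxiran-2-yl]phenolate | [Na+].[O-]c1cc(COC(=O)C(C)C)ccc1[C@]1(COC(=O)C(C)C)CO1 | intermediate
14 | 5-{[(2-methylpropanoyl)oxy]methyl}-2-[(2R)-2-{[(2-methylpropanoyl)oxy]methyl}oxiran-2-yl]phenyl (2E)-2-methylbut-2-enoate | C/C=C(\C)C(=O)Oc1cc(COC(=O)C(C)C)ccc1[C@]1(COC(=O)C(C)C)CO1 | target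

## Step count and least certain steps

Total: 7 steps. Longest linear sequence: 7 steps (1 to 14); 4 enters in step 3.

**Step 4 (key step).** The most likely failure is insufficient discrimination between the two enantiotopic CH2 groups. The ortho allyloxy group twists the aryl ring out of the plane the catalyst reads and may compete for the hydrogen-bond donor. Two further failure modes are a racemic background opening if traces of HBr form, and neighbouring-group opening of 8 by the ortho ether oxygen with loss of the allyl group. Fallback, changing the source of asymmetry: set out from 3. Bromine–magnesium exchange (iPrMgCl·LiCl) and CuI-catalysed anti-carbomagnesiation of the magnesium alkoxide of propargyl alcohol should give 2-[4-(TBS-oxymethyl)-2-(prop-2-en-1-yloxy)phenyl]prop-2-en-1-ol F1 (the same structure as A1). Sharpless asymmetric epoxidation (Ti(OiPr)4, L-(+)-diisopropyl tartrate, t-BuOOH, 4 Å molecular sieves, CH2Cl2, −20 °C) should then give {(2S)-2-[4-(TBS-oxymethyl)-2-(prop-2-en-1-yloxy)phenyl]oxiran-2-yl}methanol F2, by the usual facial rule under which allyl alcohol gives (S)-glycidol with the L-(+)-tartrate. TBAF then gives 11, where the route is rejoined.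

**Step 7.** The most likely failure is decomposition at the phenoxide stage: attack of the ortho phenoxide on the oxirane, heterolysis of the C8–O bond towards a quinone methide, or acyl scrambling between the phenoxide and the C10 isobutyrate before tigloyl chloride is added. Fallback, giving up the anionic one-pot: set out from 12. Deallylation with Pd(PPh3)4 and morpholine as a neutral allyl acceptor gives the neutral phenol {(2R)-2-[2-hydroxy-4-{[(2-methylpropanoyl)oxy]methyl}phenyl]oxiran-2-yl}methyl 2-methylpropanoate F3, which is isolated quickly and esterified with tiglic acid by carbodiimide coupling (EDC, DMAP, CH2Cl2, 0 °C) to give 14.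

**Step 3.** The most likely failures are cyclisation of the aryllithium onto the allyl double bond or proton transfer from the allylic OCH2 group if the temperature rises, and incomplete silylation of the hindered alkoxide, which would carry a free hydroxyl into step 4. Fallback with a less basic metal and a separate silylation: set out from 3. Bromine–magnesium exchange with iPrMgCl·LiCl and addition to 4 gives, after aqueous work-up, 3-[4-(TBS-oxymethyl)-2-(prop-2-en-1-yloxy)phenyl]oxetan-3-ol F4. This is purified and silylated with N-(trimethylsilyl)imidazole to give 7.

**Step 5.** The most likely failure is loss of material by closure in the wrong direction: the primary silyl ether is cleaved first and its alkoxide returns to an achiral oxetane (4-exo-tet) before the tertiary silyl ether is removed. Fallback separating desilylation from closure: set out from 9. Fluoride buffered with acetic acid (TBAF/AcOH, THF) removes the silyl groups without generating alkoxides and lets 10 be isolated. K2CO3 in methanol at 0 °C then closes the oxirane from the tertiary oxygen to give 11. No new compound is involved.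

## Further compounds

F1 | step 4 | 2-[4-(TBS-oxymethyl)-2-(prop-2-en-1-yloxy)phenyl]prop-2-en-1-ol | C=CCOc1cc(CO[Si](C)(C)C(C)(C)C)ccc1C(=C)CO
F2 | step 4 | {(2S)-2-[4-(TBS-oxymethyl)-2-(prop-2-en-1-yloxy)phenyl]oxiran-2-yl}methanol | C=CCOc1cc(CO[Si](C)(C)C(C)(C)C)ccc1[C@]1(CO)CO1
F3 | step 7 | {(2R)-2-[2-hydroxy-4-{[(2-methylpropanoyl)oxy]methyl}phenyl]oxiran-2-yl}methyl 2-methylpropanoate | Oc1cc(COC(=O)C(C)C)ccc1[C@]1(COC(=O)C(C)C)CO1
F4 | step 3 | 3-[4-(TBS-oxymethyl)-2-(prop-2-en-1-yloxy)phenyl]oxetan-3-ol | C=CCOc1cc(CO[Si](C)(C)C(C)(C)C)ccc1C1(O)COC1
F0 | step 5 | none | none
A1 | alternative 1 | 2-[4-(TBS-oxymethyl)-2-(prop-2-en-1-yloxy)phenyl]prop-2-en-1-ol | C=CCOc1cc(CO[Si](C)(C)C(C)(C)C)ccc1C(=C)CO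
A2 | alternative 2 | 2-[4-(TBS-oxymethyl)-2-(prop-2-en-1-yloxy)phenyl]propane-1,2,3-triol | C=CCOc1cc(CO[Si](C)(C)C(C)(C)C)ccc1C(O)(CO)CO
A3 | alternative 2 | (2R)-2-[4-(TBS-oxymethyl)-2-(prop-2-en-1-yloxy)phenyl]-2,3-dihydroxypropyl 2-methylpropanoate | C=CCOc1cc(CO[Si](C)(C)C(C)(C)C)ccc1[C@@](O)(CO)COC(=O)C(C)C
A4 | alternative 3 | 2-[4-{[(2-methylpropanoyl)oxy]methyl}-2-(prop-2-en-1-yloxy)phenyl]-2-oxoethyl 2-methylpropanoate | C=CCOc1cc(COC(=O)C(C)C)ccc1C(=O)COC(=O)C(C)C
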